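## Retrosynthetic overview

1. Glaucolide K ⇒ acyclic redox-active ester 17. The C9–C10 bond of the ten-membered ring and the C8–O bond of the methacrylate are made together in the last step (decarboxylative radical 1,6-addition to a 4-vinylbutenolide, allyl radical trapped by copper methacrylate).
2. 17 ⇒ aldehyde 12 + N-propanoyl thiazolidinethione 14. A syn-aldol sets C1; the carbon next to the acyl group later becomes the C10 radical.
3. Vinylbutenolide 9 ⇒ epoxy γ-hydroxy ynoate 7 + vinylmagnesium chloride + CH2O (carbometalation, aldol and lactonisation in one flask).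
4. 7 ⇒ (E)-enal 4 + methyl propiolate 5 (catalytic asymmetric alkynylation sets C6; hydroxyl-directed epoxidation sets C4 and C5). 4 ⇒ pentynyl silyl ether 1 by carboalumination.
5. Ring order: oxirane (step 4), then butenolide (step 5), then the ten-membered carbocycle (step 13).

Assumption: pent-4-yn-1-ol is bought as its tert-butyldimethylsilyl (TBS) ether 1; atom labels C1–C15 follow germacrane numbering of the target.

## Route

Step 1
Reactants: 1 tert-butyldimethyl(pent-4-yn-1-yloxy)silane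
Product: 3 (2E)-6-(tert-butyldimethylsilyloxy)-3-methylhex-2-en-1-ol, via alkenylalane 2 (not isolated)
Conditions: AlMe3, Cp2ZrCl2 (25 mol %), CH2Cl2, 0 °C → rt; n-BuLi, THF, −78 °C; (CH2O)n, → rt; dilute aq. HCl, 0 °C
Reagents that add atoms: trimethylaluminium, C[Al](C)C; formaldehyde (from paraformaldehyde), C=O
Why: Negishi zirconium-catalysed carboalumination adds methyl and aluminium syn across the terminal alkyne (methyl to the internal carbon), and the alkenylalanate is hydroxymethylated with retention, so the trisubstituted C4=C5 alkene is formed E.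

Step 2
Reactants: 3 (2E)-6-(tert-butyldimethylsilyloxy)-3-methylhex-2-en-1-ol
Product: 4 (2E)-6-(tert-butyldimethylsilyloxy)-3-methylhex-2-enal
Conditions: MnO2 (15 equiv), CH2Cl2, rt
Reagents that add atoms: none
Why: MnO2 allylic oxidation stops at the enal and does not erode the E geometry.

Step 3
Reactants: 4 (2E)-6-(tert-butyldimethylsilyloxy)-3-methylhex-2-enal; 5 methyl propiolate
Product: 6 methyl (4R,5E)-9-(tert-butyldimethylsilyloxy)-4-hydroxy-6-methylnon-5-en-2-ynoate
Conditions: ZnMe2 (2.9 equiv), (S,S)-ProPhenol (10 mol %), Ph3P=O (20 mol %), toluene, 4 °C; aq. NH4Cl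
Reagents that add atoms: none
Why: Trost zinc–ProPhenol asymmetric alkynylation delivers the zinc acetylide of 5 to one face of the enal carbonyl and sets C6 (4R in 6); the (R,R)-ligand is used instead if the facial sense turns out reversed for this enal.

Step 4
Reactants: 6 methyl (4R,5E)-9-(tert-butyldimethylsilyloxy)-4-hydroxy-6-methylnon-5-en-2-ynoate
Product: 7 methyl (4S)-4-{(2R,3R)-3-[3-(tert-butyldimethylsilyloxy)propyl]-3-methyloxiran-2-yl}-4-hydroxybut-2-ynoate
Conditions: mCPBA (1.3 equiv), CH2Cl2, −10 → 0 °C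
Reagents that add atoms: 3-chloroperoxybenzoic acid, OOC(=O)c1cccc(Cl)c1
Why: Hydroxyl-directed (Henbest) peracid epoxidation: A(1,3) strain from the methyl group cis to the carbinol holds H-6 in the alkene plane, so the hydrogen-bonded peracid attacks the face bearing OH and gives the threo epoxy alcohol (C4 R, C5 R), trans from the E alkene; the electron-poor ynoate is inert.

Step 5
Reactants: 7 methyl (4S)-4-{(2R,3R)-3-[3-(tert-butyldimethylsilyloxy)propyl]-3-methyloxiran-2-yl}-4-hydroxybut-2-ynoate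
Product: 9 (5S)-5-{(2R,3R)-3-[3-(tert-butyldimethylsilyloxy)propyl]-3-methyloxiran-2-yl}-4-ethenyl-3-(hydroxymethyl)furan-2(5H)-one, via hydroxy dienoate 8 (not isolated)
Conditions: CH2=CHMgCl (3.5 equiv), CuBr·SMe2 (20 mol %), THF, −78 °C; CH2O (gas), −78 → 0 °C; aq. NH4Cl, rt
Reagents that add atoms: vinylmagnesium chloride, C=C[Mg]Cl; formaldehyde, C=O
Why: Copper-catalysed syn-carbomagnesiation (conjugate addition) of the ynoate puts the vinyl group on C7, the metalated enoate is hydroxymethylated at C11 from the side of the small vinyl group so that the ester ends up cis to the C6 alkoxide (Z-8), and this lactonises with loss of methoxide; no stereocentre is made or touched.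

Step 6
Reactants: 9 (5S)-5-{(2R,3R)-3-[3-(tert-butyldimethylsilyloxy)propyl]-3-methyloxiran-2-yl}-4-ethenyl-3-(hydroxymethyl)furan-2(5H)-one
Product: 10 [(5S)-5-{(2R,3R)-3-[3-(tert-butyldimethylsilyloxy)propyl]-3-methyloxiran-2-yl}-4-ethenyl-2-oxo-2,5-dihydrofuran-3-yl]methyl acetate
Conditions: Ac2O, pyridine, DMAP (5 mol %), CH2Cl2, 0 °C
Reagents that add atoms: acetic anhydride, CC(=O)OC(C)=O
Why: DMAP-catalysed O-acetylation of the only free hydroxyl installs the C13 acetate.

Step 7
Reactants: 10 [(5S)-5-{(2R,3R)-3-[3-(tert-butyldimethylsilyloxy)propyl]-3-methyloxiran-2-yl}-4-ethenyl-2-oxo-2,5-dihydrofuran-3-yl]methyl acetate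
Product: 11 [(5S)-4-ethenyl-5-{(2R,3R)-3-(3-hydroxypropyl)-3-methyloxiran-2-yl}-2-oxo-2,5-dihydrofuran-3-yl]methyl acetate
Conditions: TBAF, AcOH (1:1, 1.5 equiv), THF, 0 °C → rt
Reagents that add atoms: none
Why: Fluoride desilylation buffered with acetic acid keeps the medium non-basic, so the acidic H-6 next to the epoxide and the acetate are untouched.

Step 8
Reactants: 11 [(5S)-4-ethenyl-5-{(2R,3R)-3-(3-hydroxypropyl)-3-methyloxiran-2-yl}-2-oxo-2,5-dihydrofuran-3-yl]methyl acetate
Product: 12 [(5S)-4-ethenyl-5-{(2R,3R)-3-methyl-3-(3-oxopropyl)oxiran-2-yl}-2-oxo-2,5-dihydrofuran-3-yl]methyl acetate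
Conditions: Dess–Martin periodinane, pyridine, CH2Cl2, 0 °C → rt
Reagents that add atoms: none
Why: Dess–Martin oxidation of the primary alcohol under buffered conditions leaves the epoxide, diene and esters intact and gives the C1 aldehyde.

Step 9
Reactants: 13 propanoyl chloride
Product: 14 1-[(4S)-4-benzyl-2-thioxo-1,3-thiazolidin-3-yl]propan-1-one
Conditions: (4S)-4-benzyl-1,3-thiazolidine-2-thione, Et3N, DMAP (5 mol %), CH2Cl2, 0 °C
Reagents that add atoms: (4S)-4-benzyl-1,3-thiazolidine-2-thione, S=C1N[C@@H](Cc2ccccc2)CS1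
Why: N-acylation of the thiazolidinethione attaches the propanoyl unit (C10, C14 and the carboxyl carbon) to a chiral auxiliary that later also serves as an activated acyl donor.

Step 10
Reactants: 12 [(5S)-4-ethenyl-5-{(2R,3R)-3-methyl-3-(3-oxopropyl)oxiran-2-yl}-2-oxo-2,5-dihydrofuran-3-yl]methyl acetate; 14 1-[(4S)-4-benzyl-2-thioxo-1,3-thiazolidin-3-yl]propan-1-one
Product: 15 [(5S)-5-{(2R,3R)-3-[(3S,4R)-5-((4S)-4-benzyl-2-thioxo-1,3-thiazolidin-3-yl)-3-hydroxy-4-methyl-5-oxopentyl]-3-methyloxiran-2-yl}-4-ethenyl-2-oxo-2,5-dihydrofuran-3-yl]methyl acetate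
Conditions: 14 (1.5 equiv), Sn(OTf)2 (1.6 equiv), N-ethylpiperidine (1.8 equiv), CH2Cl2, −50 °C; then 12, −78 °C; pH 7 buffer
Reagents that add atoms: none
Why: Nagao–Mukaiyama tin-enolate aldol: the Z-enolate of divalent tin reacts through a thione-chelated chair transition state to give the syn aldol, the 4-benzyl group shielding one face so that the carbinol C1 is S (the antipodal auxiliary is used if the sense is reversed); the C10 centre made here is erased in step 13.

Step 11
Reactants: 15 [(5S)-5-{(2R,3R)-3-[(3S,4R)-5-((4S)-4-benzyl-2-thioxo-1,3-thiazolidin-3-yl)-3-hydroxy-4-methyl-5-oxopentyl]-3-methyloxiran-2-yl}-4-ethenyl-2-oxo-2,5-dihydrofuran-3-yl]methyl acetate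
Product: 16 (3S,4R)-3-O-acetate of 15
Conditions: Ac2O, pyridine, CH2Cl2, 0 °C → rt
Reagents that add atoms: acetic anhydride, CC(=O)OC(C)=O
Why: Pyridine-mediated acetylation installs the C1 acetate with retention; DMAP is left out to avoid β-elimination of the activated aldol.

Step 12
Reactants: 16 (3S,4R)-3-O-acetate of 15
Product: 17 1,3-dioxoisoindolin-2-yl (2R,3S)-3-acetoxy-5-[(2R,3R)-3-{(2S)-4-(acetoxymethyl)-3-ethenyl-5-oxo-2,5-dihydrofuran-2-yl}-2-methyloxiran-2-yl]-2-methylpentanoate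
Conditions: N-hydroxyphthalimide (1.2 equiv), imidazole (20 mol %), CH2Cl2, 0 °C → rt
Reagents that add atoms: N-hydroxyphthalimide, O=C1c2ccccc2C(=O)N1O
Why: Proposed new method: N-acylthiazolidinethiones are activated amides that undergo mild base-catalysed alcoholysis, aminolysis and hydroxylaminolysis, so the N-hydroxyphthalimide anion should add to the exocyclic carbonyl and expel the thiazolidinethione to give the redox-active ester without a free-acid stage; the closest known reaction type is the DMAP- or imidazole-catalysed transacylation of N-acylthiazolidinethiones with alcohols and N-hydroxy amines.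

Step 13
Reactants: 17 1,3-dioxoisoindolin-2-yl (2R,3S)-3-acetoxy-5-[(2R,3R)-3-{(2S)-4-(acetoxymethyl)-3-ethenyl-5-oxo-2,5-dihydrofuran-2-yl}-2-methyloxiran-2-yl]-2-methylpentanoate
Product: 20 glaucolide K, via secondary alkyl radical 18 (not isolated), via macrocyclic allyl radical 19 (not isolated)
Conditions: fac-Ir(ppy)3 (1 mol %), Cu(MeCN)4PF6 (10 mol %), (S,S)-t-Bu-box (12 mol %), potassium methacrylate (2 equiv), 18-crown-6 (20 mol %), MeCN/CH2Cl2, 0.001 mol/L (17 added over 12 h), 450 nm LEDs, 20 °C; aq. NH4Cl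
Reagents that add atoms: potassium methacrylate, C=C(C)C(=O)[O-].[K+]
Why: Proposed new method: the excited trivalent iridium complex reduces the N-acyloxyphthalimide, loss of CO2 gives the nucleophilic secondary radical 18, which closes the ten-membered ring by decarboxylative Giese-type 1,6-addition to the terminal carbon of the electron-poor 4-vinylbutenolide to give the stabilised allyl radical 19; divalent copper methacrylate (formed when tetravalent iridium oxidises monovalent copper) captures 19, and carbon–oxygen reductive elimination from trivalent copper at the less hindered C8 terminus delivers the methacrylate and restores the butenolide without an enolate that could expel the C13 acetate; the closest known reactions are photoredox decarboxylative 1,6-additions of N-acyloxyphthalimide-derived radicals to 4-vinylbutenolides, decarboxylative Giese macrocyclisations and copper–bisoxazoline-catalysed radical carbo-acyloxylation of 1,3-dienes (radical Kharasch–Sosnovsky type); C10 is set in the ring closure (methyl pseudo-equatorial and syn to the C1 acetate is the expected, not assured, outcome) and C8 in the ligand-controlled carbon–oxygen bond formation, while the carboxylate salt and high dilution suppress radical addition to methacrylate.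

## Compound list

1 | tert-butyldimethyl(pent-4-yn-1-yloxy)silane | C#CCCCO[Si](C)(C)C(C)(C)C | starting material
2 | [(1E)-5-(tert-butyldimethylsilyloxy)-2-methylpent-1-en-1-yl]dimethylalane | CC(C)(C)[Si](C)(C)OCCC/C(C)=C/[Al](C)C | intermediate
3 | (2E)-6-(tert-butyldimethylsilyloxy)-3-methylhex-2-en-1-ol | CC(C)(C)[Si](C)(C)OCCC/C(C)=C/CO | intermediate
4 | (2E)-6-(tert-butyldimethylsilyloxy)-3-methylhex-2-enal | CC(C)(C)[Si](C)(C)OCCC/C(C)=C/C=O | intermediate
5 | methyl propiolate (methyl prop-2-ynoate) | C#CC(=O)OC | starting material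
6 | methyl (4R,5E)-9-(tert-butyldimethylsilyloxy)-4-hydroxy-6-methylnon-5-en-2-ynoate | CC(C)(C)[Si](C)(C)OCCC/C(C)=C/[C@@H](O)C#CC(=O)OC | intermediate
7 | methyl (4S)-4-{(2R,3R)-3-[3-(tert-butyldimethylsilyloxy)propyl]-3-methyloxiran-2-yl}-4-hydroxybut-2-ynoate | CC(C)(C)[Si](C)(C)OCCC[C@@]1(C)O[C@@H]1[C@@H](O)C#CC(=O)OC | intermediate
8 | methyl (2Z)-3-[(S)-{(2R,3R)-3-[3-(tert-butyldimethylsilyloxy)propyl]-3-methyloxiran-2-yl}(hydroxy)methyl]-2-(hydroxymethyl)penta-2,4-dienoate (present as its magnesium alkoxide) | CC(C)(C)[Si](C)(C)OCCC[C@@]1(C)O[C@@H]1[C@@H](O)/C(C=C)=C(CO)\C(=O)OC | intermediate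
9 | (5S)-5-{(2R,3R)-3-[3-(tert-butyldimethylsilyloxy)propyl]-3-methyloxiran-2-yl}-4-ethenyl-3-(hydroxymethyl)furan-2(5H)-one | CC(C)(C)[Si](C)(C)OCCC[C@@]1(C)O[C@@H]1[C@H]1OC(=O)C(CO)=C1C=C | intermediate
10 | [(5S)-5-{(2R,3R)-3-[3-(tert-butyldimethylsilyloxy)propyl]-3-methyloxiran-2-yl}-4-ethenyl-2-oxo-2,5-dihydrofuran-3-yl]methyl acetate | CC(C)(C)[Si](C)(C)OCCC[C@@]1(C)O[C@@H]1[C@H]1OC(=O)C(COC(C)=O)=C1C=C | intermediate
11 | [(5S)-4-ethenyl-5-{(2R,3R)-3-(3-hydroxypropyl)-3-methyloxiran-2-yl}-2-oxo-2,5-dihydrofuran-3-yl]methyl acetate | OCCC[C@@]1(C)O[C@@H]1[C@H]1OC(=O)C(COC(C)=O)=C1C=C | intermediate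
12 | [(5S)-4-ethenyl-5-{(2R,3R)-3-methyl-3-(3-oxopropyl)oxiran-2-yl}-2-oxo-2,5-dihydrofuran-3-yl]methyl acetate | O=CCC[C@@]1(C)O[C@@H]1[C@H]1OC(=O)C(COC(C)=O)=C1C=C | intermediate
13 | propanoyl chloride | CCC(Cl)=O | starting material
14 | 1-[(4S)-4-benzyl-2-thioxo-1,3-thiazolidin-3-yl]propan-1-one | CCC(=O)N1[C@@H](Cc2ccccc2)CSC1=S | intermediate
15 | [(5S)-5-{(2R,3R)-3-[(3S,4R)-5-((4S)-4-benzyl-2-thioxo-1,3-thiazolidin-3-yl)-3-hydroxy-4-methyl-5-oxopentyl]-3-methyloxiran-2-yl}-4-ethenyl-2-oxo-2,5-dihydrofuran-3-yl]methyl acetate (syn-aldol) | S=C1SC[C@H](Cc2ccccc2)N1C(=O)[C@H](C)[C@@H](O)CC[C@@]3(C)O[C@@H]3[C@H]3OC(=O)C(COC(C)=O)=C3C=C | intermediate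
16 | (3S,4R)-3-O-acetate of 15 | S=C1SC[C@H](Cc2ccccc2)N1C(=O)[C@H](C)[C@@H](OC(C)=O)CC[C@@]3(C)O[C@@H]3[C@H]3OC(=O)C(COC(C)=O)=C3C=C | intermediate
17 | 1,3-dioxoisoindolin-2-yl (2R,3S)-3-acetoxy-5-[(2R,3R)-3-{(2S)-4-(acetoxymethyl)-3-ethenyl-5-oxo-2,5-dihydrofuran-2-yl}-2-methyloxiran-2-yl]-2-methylpentanoate | O=C(ON1C(=O)c2ccccc2C1=O)[C@H](C)[C@@H](OC(C)=O)CC[C@@]3(C)O[C@@H]3[C@H]3OC(=O)C(COC(C)=O)=C3C=C | intermediate
18 | secondary C10 radical: (3R)-3-acetoxy-5-[(2R,3R)-3-{(2S)-4-(acetoxymethyl)-3-ethenyl-5-oxo-2,5-dihydrofuran-2-yl}-2-methyloxiran-2-yl]pentan-2-yl | C[CH][C@@H](OC(C)=O)CC[C@@]1(C)O[C@@H]1[C@H]1OC(=O)C(COC(C)=O)=C1C=C | intermediate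
19 | ten-membered allyl radical (C8/C11 delocalised, drawn at C8) of (1S,4R,5R,6S,10S)-1,13-diacetoxy-4,5-epoxygermacr-7(11)-en-12,6-olide | [CH]1C[C@H](C)[C@@H](OC(C)=O)CC[C@@]2(C)O[C@@H]2[C@H]2OC(=O)C(COC(C)=O)=C12 | intermediate
20 | glaucolide K, (1S,4R,5R,6S,8S,10S)-1,13-diacetoxy-4,5-epoxy-8-(methacryloyloxy)germacr-7(11)-en-12,6-olide | C=C(C)C(=O)O[C@H]1C[C@H](C)[C@@H](OC(C)=O)CC[C@@]2(C)O[C@@H]2[C@H]2OC(=O)C(COC(C)=O)=C12 | target

## Step count and risks

Total steps: 13. Longest linear sequence: 12 (steps 1–8 and 10–13; step 9 is a one-step side branch).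

The three steps most likely to fail:

**Step 13 (ring closure with acyloxylation).** Closing a ten-membered ring by radical addition is slow, so capture of radical 18 by copper or by methacrylate, or carbon–nitrogen coupling with phthalimide, may win. The configurations at C10 and C8 rest on the ring-closing transition state and on the ligand and are not assured. Fallback, setting out from aldehyde 12 and coming back at 20: (Z)-crotylboration with B-[(Z)-but-2-enyl]diisopinocampheylborane (antipode chosen for 1S,10S) gives the syn homoallylic alcohol F1, which fixes C1 and C10 by reagent control. Acetylation gives the diene acetate F2. Ring-closing metathesis of the two vinyl groups with the second-generation Hoveyda–Grubbs catalyst at high dilution gives the ten-membered 8,9-alkene F3. Mukaiyama hydration (Mn(dpm)3, PhSiH3, O2; hydrogen atom to C9, oxygen at C8) gives the 8S alcohol F4 together with its 8R epimer F5. F4 is esterified with methacrylic anhydride and F5 is inverted by Mitsunobu reaction with methacrylic acid; both give 20.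

**Step 5 (carbometalation, formaldehyde aldol, lactonisation).** Trapping of the metalated enoate by formaldehyde may be inefficient, and the magnesium alkoxide next to the epoxide could rearrange. Fallback, setting out from 7 and coming back at 9: the same copper-catalysed vinyl addition is quenched with iodine instead of formaldehyde to give, after lactonisation, the 3-iodobutenolide F6. Stille coupling of F6 with (tributylstannyl)methanol and Pd(PPh3)4 then installs the hydroxymethyl group and gives 9.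

**Step 12 (direct transfer of the acyl group to N-hydroxyphthalimide).** The reaction is unprecedented in this exact form, and the β-acetoxy acyl donor can eliminate acetic acid under base. Fallback, setting out from 16 and coming back at 17: DMAP-catalysed alcoholysis of 16 with 2-(trimethylsilyl)ethanol gives the 2-(trimethylsilyl)ethyl ester F7. Fluoride cleavage with TASF gives the free acid F8. Coupling of F8 with N-hydroxyphthalimide and N,N′-diisopropylcarbodiimide gives 17.

## Further compounds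

F1 | step 13 | [(5S)-4-ethenyl-5-{(2R,3R)-3-[(3S,4S)-3-hydroxy-4-methylhex-5-en-1-yl]-3-methyloxiran-2-yl}-2-oxo-2,5-dihydrofuran-3-yl]methyl acetate | C=C[C@H](C)[C@@H](O)CC[C@@]1(C)O[C@@H]1[C@H]1OC(=O)C(COC(C)=O)=C1C=C
F2 | step 13 | (3S,4S)-3-O-acetate of F1 | C=C[C@H](C)[C@@H](OC(C)=O)CC[C@@]1(C)O[C@@H]1[C@H]1OC(=O)C(COC(C)=O)=C1C=C
F3 | step 13 | (1S,4R,5R,6S,8Z,10S)-1,13-diacetoxy-4,5-epoxygermacra-7(11),8-dien-12,6-olide | CC(=O)O[C@H]1CC[C@@]2(C)O[C@@H]2[C@H]2OC(=O)C(COC(C)=O)=C2/C=C\[C@@H]1C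
F4 | step 13 | (1S,4R,5R,6S,8S,10S)-1,13-diacetoxy-4,5-epoxy-8-hydroxygermacr-7(11)-en-12,6-olide | O[C@H]1C[C@H](C)[C@@H](OC(C)=O)CC[C@@]2(C)O[C@@H]2[C@H]2OC(=O)C(COC(C)=O)=C12
F5 | step 13 | (1S,4R,5R,6S,8R,10S)-1,13-diacetoxy-4,5-epoxy-8-hydroxygermacr-7(11)-en-12,6-olide | O[C@@H]1C[C@H](C)[C@@H](OC(C)=O)CC[C@@]2(C)O[C@@H]2[C@H]2OC(=O)C(COC(C)=O)=C12
F6 | step 5 | (5S)-5-{(2R,3R)-3-[3-(tert-butyldimethylsilyloxy)propyl]-3-methyloxiran-2-yl}-4-ethenyl-3-iodofuran-2(5H)-one | CC(C)(C)[Si](C)(C)OCCC[C@@]1(C)O[C@@H]1[C@H]1OC(=O)C(I)=C1C=C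
F7 | step 12 | 2-(trimethylsilyl)ethyl (2R,3S)-3-acetoxy-5-[(2R,3R)-3-{(2S)-4-(acetoxymethyl)-3-ethenyl-5-oxo-2,5-dihydrofuran-2-yl}-2-methyloxiran-2-yl]-2-methylpentanoate | C[Si](C)(C)CCOC(=O)[C@H](C)[C@@H](OC(C)=O)CC[C@@]1(C)O[C@@H]1[C@H]1OC(=O)C(COC(C)=O)=C1C=C
F8 | step 12 | (2R,3S)-3-acetoxy-5-[(2R,3R)-3-{(2S)-4-(acetoxymethyl)-3-ethenyl-5-oxo-2,5-dihydrofuran-2-yl}-2-methyloxiran-2-yl]-2-methylpentanoic acid | OC(=O)[C@H](C)[C@@H](OC(C)=O)CC[C@@]1(C)O[C@@H]1[C@H]1OC(=O)C(COC(C)=O)=C1C=C
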